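Two questions stand, target and isomer of the product at 5.0 min, and both hang on one curve.

- target at 5.0 min, in percent of the starting material charged
- isomer of the product at 5.0 min, in percent of the starting material charged

| setting | birch | larch | oak | flask |
|---|---|---|---|---|
| starting material | 0.67 mM | 1.5 mM | 1 mM | 1.0 mM |
| partner | 0.95 mM (fed, over 0.80 s) | 0.95 mM (fed, over 0.80 s) | 0.47 mM (fed, over 0.80 s) | 0.950 mM (fed, over 0.80 s) |
| remark | run made earlier | run made earlier | run made earlier |  |
| time |  |  |  | 5.0 min |

| run | time / min | target / % | isomer of the product / % |
|---|---|---|---|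
| birch | 0.667 | 9.5 | 70.9 |
| birch | 1.33 | 8.8 | 71.5 |
| birch | 2.00 | 10.0 | 71.3 |
| birch | 2.50 | 9.7 | 71.4 |
| birch | 3.00 | 10.4 | 70.6 |
| birch | 4.00 | 9.3 | 70.0 |
| larch | 0.250 | 6.7 | 50.4 |
| larch | 0.833 | 6.7 | 51.9 |
| larch | 1.33 | 7.4 | 51.5 |
| larch | 2.00 | 6.3 | 51.2 |
| larch | 3.00 | 6.6 | 51.7 |
| larch | 4.00 | 7.2 | 51.7 |
| oak | 0.833 | 5.5 | 38.8 |
| oak | 1.50 | 5.0 | 39.4 |
| oak | 2.50 | 5.6 | 40.0 |
| oak | 3.00 | 5.1 | 39.5 |
| oak | 4.00 | 6.8 | 40.2 |

(scatter of a reading: 0.5 percentage points)

- a reading or a percentage of target counts all its forms, free or not

The birch run reads 70.9% of isomer at 0.667 min and 70.0% at 4.00 min, a plateau from its first point, so the curve worth drawing is total product, target plus isomer, against equivalents of partner. Its zero of scale is the stoichiometric case, where each partner ends in one product: slope one from the origin, a break at one equivalent, then a level at the full charge of starting material.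

Capture is the height of a run against that slope, product per partner charged. The oak run, at 0.470 equivalents, totals 45.2%, a capture of 96.1%. The larch run, at 0.633, totals 58.2%, a capture of 91.9%. The birch run, past the break at 1.42, averages 9.62% of target and 70.9% of isomer, so it totals 80.6% and captures 56.8%.

The flask sits at 0.950, its charge of partner smaller than its charge of starting material. A straight line from larch to birch gives 77.8%, this flask's capture, product per partner charged. The reckoned total for the flask is then 73.9%, and the target share read from the birch run, 11.9%, splits it into 8.79% of target and 65.1% of isomer.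

The forecast stands a little higher, at 9.1% of target (8% to 10.2%) and 67% of isomer (61% to 72%), holding that “each run finishes almost at once”.

The flask gives 8.41% of target and 63.1% of isomer, inside both ranges of the forecast.

    crystals ⇌ target, rate k1*(cs1 - [target]) while solid is left; crystals form when [target] > cs1 (solubility = 0.870 mM, k = 37.0 /s)
    starting material → open intermediate (k = 0.550 /s)
    open intermediate + second intermediate → target (k = 2800 /M/s)
    2 open intermediate → homo product (k = 2300 /M/s)
    target ⇌ isomer of the product (K = 7.50, k = 0.450 /s)
    partner → second intermediate (k = 2.60 /s)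

The flask's capture comes to 75.2% against the reckoned 77.8%, and its [second intermediate] stands at 0.235 mM at 5.00 min, which is 24.8% of the partner charged. The neighbour flask charged with 1.6 mM of partner, 1.60 equiv, captures 52.8%, less than the 77.8% reckoned for the flask, and ends with [second intermediate] at 0.755 mM.

The readings are simulated for substances that don't exist; scatter was added.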